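**Retrosynthetic overview**
1. Target ⇒ 3β-hydroxy-8-methylidene-decalin-9-one + (3E,7E)-homofarnesyl organocerium: 1,2-addition makes C9–C11, then Pd/formate reduction of the tertiary allylic carbonate leaves the exocyclic C8 methylene and 9α-H.
2. That decalone ⇒ trans-fused 4,4,10-trimethyl-decalin-3-one (C9 ketal), whose ring A (C1, C2, C3, C4, C5, C10) is made from a cyclopentane (C1, C2, C3, C5, C10) by insertion of C4 between C3 and C5.
3. Enabling feature: the carbinol carbon C3 of the five-membered ring carries an isopropenyl group (C4 with both methyls) and is bonded to the ring-fusion alkene C5=C6 (a 1-alkenyl-1-isopropenylcyclopentanol), so a radical at C4 can take C5 over from C3.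
4. This hydrindenol ⇒ enedione ⇒ cis α-ketol from an enantioselective NHC benzoin desymmetrisation of the Michael adduct of 2-methylcyclohexane-1,3-dione and acrolein (sets C10).
5. Ring order: ring B is bought; five-membered ring in step 2; six-membered ring A by ring enlargement in step 6; C5, C3 and C9 follow in steps 6, 7 and 11.

Key step: step 6

Remark: (3E,7E)-homofarnesol is taken as purchasable; locants C1–C11 and α/β are those of the decalin core of the target (C3 carbinol, C4 gem-dimethyl carbon, C5/C10 ring fusion, C8 methylene-bearing carbon, C9 side-chain carbon, C11 first side-chain carbon; the C10 methyl is β).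

Step 1
Reactants: 1 2-methylcyclohexane-1,3-dione; 2 acrolein
Product: 3 3-(1-methyl-2,6-dioxocyclohexyl)propanal
Conditions: H2O, rt
Reagents that add atoms: none
Why: Michael addition of the enolised 1,3-dione to acrolein forms the quaternary carbon (future C10), which is not yet stereogenic because its two ring carbonyls are equivalent.

Step 2
Reactants: 3 3-(1-methyl-2,6-dioxocyclohexyl)propanal
Product: 4 (3aS,7aR)-7a-hydroxy-3a-methylhexahydro-1H-indene-1,4(2H)-dione (cis-fused α-ketol)
Conditions: chiral aminoindanol-derived N-C6F5 triazolium tetrafluoroborate (10 mol %), Et3N, toluene, rt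
Reagents that add atoms: none
Why: Enantioselective intramolecular crossed benzoin reaction, in which the chiral Breslow intermediate (acyl anion at future C3) adds to one of the two enantiotopic ketones (desymmetrisation under catalyst control), closing the five-membered ring 5-exo-trig and fixing C10; the precatalyst enantiomer is chosen that gives the (3aS) series.

Step 3
Reactants: 4 (3aS,7aR)-7a-hydroxy-3a-methylhexahydro-1H-indene-1,4(2H)-dione
Product: 5 (S)-3a-methyl-3,3a,5,6-tetrahydro-1H-indene-1,4(2H)-dione
Conditions: Burgess reagent, THF, 50 °C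
Reagents that add atoms: none
Why: Burgess dehydration (syn-elimination of the sulfamate) of the tertiary α-ketol can only take the C6 hydrogen and gives the conjugated enone C3(=O)–C5=C6, erasing the carbinol stereocentre.

Step 4
Reactants: 5 (S)-3a-methyl-3,3a,5,6-tetrahydro-1H-indene-1,4(2H)-dione
Product: 6 (3aS)-4,4-(ethylenedioxy)-3a-methyl-2,3,3a,4,5,6-hexahydro-1H-inden-1-one
Conditions: ethylene glycol, p-TsOH (cat.), benzene, reflux (Dean–Stark)
Reagents that add atoms: ethylene glycol, OCCO
Why: Chemoselective acid-catalysed ketalisation, since the saturated cyclohexanone carbonyl (C9) reacts much faster than the conjugated cyclopentenone carbonyl (C3).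

Step 5
Reactants: 6 (3aS)-4,4-(ethylenedioxy)-3a-methyl-2,3,3a,4,5,6-hexahydro-1H-inden-1-one
Product: 7 (3aS)-4,4-(ethylenedioxy)-3a-methyl-1-(prop-1-en-2-yl)-2,3,3a,4,5,6-hexahydro-1H-inden-1-ol (both epimers at the carbinol carbon)
Conditions: isopropenylmagnesium bromide, CeCl3, THF, −78 °C
Reagents that add atoms: isopropenylmagnesium bromide, C=C(C)[Mg]Br
Why: Organocerium 1,2-addition to the enone carbonyl without conjugate addition or enolisation; the new carbinol centre need not be controlled because it becomes sp2 in step 6.

Step 6
Reactants: 7 (3aS)-4,4-(ethylenedioxy)-3a-methyl-1-(prop-1-en-2-yl)-2,3,3a,4,5,6-hexahydro-1H-inden-1-ol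
Product: 9 9,9-(ethylenedioxy)-4,4,10β-trimethyl-5α-decalin-3-one, via ring-enlarged decal-5-en-3-one 8 (not isolated)
Conditions: Mn(dpm)3 (10 mol %), PhSiH3, t-BuOOH, i-PrOH, 22 °C
Reagents that add atoms: none
Why: Proposed new method: Mn–H transfers H• to the CH2 terminus of the isopropenyl group to give the tertiary radical at C4, which attacks the ring-fusion alkene carbon C5 (3-exo-trig); the cyclopropylcarbinyl radical at C6 reopens by cleaving the old ring bond C3–C5, so C5 has moved from C3 to C4 (radical 1,2-alkenyl shift), the cyclopentane has become ring A and the ketyl radical at C3 is oxidised to ketone 8. The closest known reactions are radical and radical–polar-crossover semipinacol rearrangements of allylic alcohols with 1,2-aryl or 1,2-alkenyl migration and MHAT hydrogenation of hindered alkenes; running both in one flask on a 1-alkenyl-1-isopropenylcyclopentanol is new. Ring A is not closed by a cyclisation but by ring enlargement (transient 3-exo-trig closure, then β-scission), and ring B is untouched. In the same medium a second MHAT to C6 of the hindered C5=C6 alkene of 8 gives the tertiary C5 radical, which takes up H• on the α-face, opposite the axial methyl groups on C10 and C4, so the trans ring fusion (5α-H) is set under substrate control by C10, and both carbinol epimers of 7 converge because C3 becomes sp2. The step needs HAT at the isopropenyl group before the trisubstituted alkene (1,1-disubstituted alkenes react much faster), migration of C5 and not C2 (only the sp2 carbon can migrate in the radical manifold) and rearrangement faster than reduction of the first radical (favoured by the gem-disubstituted 3-butenyl radical geometry and the stabilised ketyl product).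

Step 7
Reactants: 9 9,9-(ethylenedioxy)-4,4,10β-trimethyl-5α-decalin-3-one
Product: 11 3β-hydroxy-4,4,10β-trimethyl-5α-decalin-9-one, via hydroxy ketal 10 (not isolated)
Conditions: NaBH4, MeOH, 0 °C; then 2 M HCl, THF, rt
Reagents that add atoms: water, O
Why: Hydride attacks the hindered 4,4-dimethyl ketone axially from the α-face (the β-face is blocked by the axial 4β- and 10β-methyl groups) to give the equatorial 3β-alcohol, and aqueous acid then hydrolyses the dioxolane to the C9 ketone.

Step 8
Reactants: 11 3β-hydroxy-4,4,10β-trimethyl-5α-decalin-9-one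
Product: 12 3β-hydroxy-4,4,10β-trimethyl-8-methylidene-5α-decalin-9-one
Conditions: paraformaldehyde, N-methylanilinium trifluoroacetate, THF, reflux
Reagents that add atoms: formaldehyde (from paraformaldehyde), C=O
Why: α-Methylenation by Mannich condensation–elimination can only occur at C8, the sole enolisable position of the C9 ketone (C10 is quaternary).

Step 9
Reactants: 13 (3E,7E)-4,8,12-trimethyltrideca-3,7,11-trien-1-ol (homofarnesol)
Product: 14 (3E,7E)-1-bromo-4,8,12-trimethyltrideca-3,7,11-triene (homofarnesyl bromide)
Conditions: CBr4, PPh3, CH2Cl2, 0 °C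
Reagents that add atoms: carbon tetrabromide, BrC(Br)(Br)Br
Why: Appel bromination of the primary alcohol leaves the trisubstituted alkenes and their E geometry untouched.

Step 10
Reactants: 12 3β-hydroxy-4,4,10β-trimethyl-8-methylidene-5α-decalin-9-one; 14 (3E,7E)-homofarnesyl bromide
Product: 16 9α-[(3E,7E)-homofarnesyl]-4,4,10β-trimethyl-8-methylidene-5α-decalin-3β,9β-diyl bis(methyl carbonate), via diol 15 (not isolated)
Conditions: 14, Mg, THF, then CeCl3, −78 °C; add 12 (pre-treated with LiHMDS, 1 equiv); then ClCO2Me, −78 → 0 °C
Reagents that add atoms: methyl chloroformate, COC(=O)Cl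
Why: 1,2-Addition of the non-basic organocerium reagent to the hindered enone carbonyl (expected from the α-face, anti to the angular methyl) followed by acylation of both alkoxides; the C9 configuration is inconsequential because C9 becomes a π-allyl terminus in step 11.

Step 11
Reactants: 16 9α-[(3E,7E)-homofarnesyl]-4,4,10β-trimethyl-8-methylidene-5α-decalin-3β,9β-diyl bis(methyl carbonate)
Product: 17 9β-[(3E,7E)-homofarnesyl]-4,4,10β-trimethyl-8-methylidene-5α-decalin-3β-yl methyl carbonate (9α-H)
Conditions: Pd(OAc)2 (5 mol %), n-Bu3P, HCO2H, Et3N, THF, 40 °C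
Reagents that add atoms: none
Why: Palladium-catalysed formate hydrogenolysis of the tertiary allylic carbonate (Tsuji-type reduction) delivers hydride from palladium to the more substituted allyl terminus C9, leaving the exocyclic C8 methylene, and it does so on the α-face where palladium sits (the β-face is shielded by the angular methyl and the CH2 terminus allows π–σ–π face exchange), which sets 9α-H with the side chain β.

Step 12
Reactants: 17 9β-[(3E,7E)-homofarnesyl]-4,4,10β-trimethyl-8-methylidene-5α-decalin-3β-yl methyl carbonate
Product: 18 9β-[(3E,7E)-4,8,12-trimethyltrideca-3,7,11-trien-1-yl]-4,4,10β-trimethyl-8-methylidene-5α-decalin-3β-ol (target, 3S,5R,9S,10R)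
Conditions: K2CO3, MeOH, rt
Reagents that add atoms: none
Why: Base-catalysed transesterification removes the secondary methyl carbonate and frees the 3β-alcohol without touching the alkenes or any stereocentre.

**Compound list**
1 | 2-methylcyclohexane-1,3-dione | CC1C(=O)CCCC1=O | starting material
2 | acrolein | C=CC=O | starting material
3 | 3-(1-methyl-2,6-dioxocyclohexyl)propanal | O=CCCC1(C)C(=O)CCCC1=O | intermediate
4 | (3aS,7aR)-7a-hydroxy-3a-methylhexahydro-1H-indene-1,4(2H)-dione (OH and CH3 cis) | O=C1CC[C@]2(C)C(=O)CCC[C@]12O | intermediate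
5 | (S)-3a-methyl-3,3a,5,6-tetrahydro-1H-indene-1,4(2H)-dione | O=C1CC[C@]2(C)C(=O)CCC=C12 | intermediate
6 | (3aS)-4,4-(ethylenedioxy)-3a-methyl-2,3,3a,4,5,6-hexahydro-1H-inden-1-one | O=C1CC[C@]2(C)C3(OCCO3)CCC=C12 | intermediate
7 | (3aS)-4,4-(ethylenedioxy)-3a-methyl-1-(prop-1-en-2-yl)-2,3,3a,4,5,6-hexahydro-1H-inden-1-ol, both carbinol epimers | CC(=C)C1(O)CC[C@]2(C)C3(OCCO3)CCC=C12 | intermediate
8 | 9,9-(ethylenedioxy)-4,4,10β-trimethyldecal-5-en-3-one | O=C1CC[C@]2(C)C3(OCCO3)CCC=C2C1(C)C | intermediate (not isolated)
9 | 9,9-(ethylenedioxy)-4,4,10β-trimethyl-5α-decalin-3-one (trans-fused) | O=C1CC[C@]2(C)C3(OCCO3)CCC[C@H]2C1(C)C | intermediate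
10 | 9,9-(ethylenedioxy)-4,4,10β-trimethyl-5α-decalin-3β-ol | O[C@H]1CC[C@]2(C)C3(OCCO3)CCC[C@H]2C1(C)C | intermediate (not isolated)
11 | 3β-hydroxy-4,4,10β-trimethyl-5α-decalin-9-one | O[C@H]1CC[C@]2(C)C(=O)CCC[C@H]2C1(C)C | intermediate
12 | 3β-hydroxy-4,4,10β-trimethyl-8-methylidene-5α-decalin-9-one | O[C@H]1CC[C@]2(C)C(=O)C(=C)CC[C@H]2C1(C)C | intermediate
13 | (3E,7E)-4,8,12-trimethyltrideca-3,7,11-trien-1-ol (homofarnesol) | OCC/C=C(\C)CC/C=C(\C)CCC=C(C)C | starting material
14 | (3E,7E)-1-bromo-4,8,12-trimethyltrideca-3,7,11-triene | BrCC/C=C(\C)CC/C=C(\C)CCC=C(C)C | intermediate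
15 | 9α-[(3E,7E)-homofarnesyl]-4,4,10β-trimethyl-8-methylidene-5α-decalin-3β,9β-diol (9-epimer equally usable) | O[C@H]1CC[C@]2(C)[C@](O)(CC/C=C(\C)CC/C=C(\C)CCC=C(C)C)C(=C)CC[C@H]2C1(C)C | intermediate (not isolated)
16 | bis(methyl carbonate) of 15 | COC(=O)O[C@H]1CC[C@]2(C)[C@](OC(=O)OC)(CC/C=C(\C)CC/C=C(\C)CCC=C(C)C)C(=C)CC[C@H]2C1(C)C | intermediate
17 | 3-O-methyl carbonate of the target (9α-H, side chain 9β) | COC(=O)O[C@H]1CC[C@]2(C)[C@@H](CC/C=C(\C)CC/C=C(\C)CCC=C(C)C)C(=C)CC[C@H]2C1(C)C | intermediate
18 | (3S,5R,9S,10R)-9-[(3E,7E)-4,8,12-trimethyltrideca-3,7,11-trien-1-yl]-4,4,10-trimethyl-8-methylidenedecalin-3-ol | C=C1CC[C@H]2C(C)(C)[C@@H](O)CC[C@]2(C)[C@H]1CC/C=C(\C)CC/C=C(\C)CCC=C(C)C | target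

**Step count and risks**
Total step count: 12. Longest linear sequence: 11 (steps 1–8 and 10–12; step 9 is the side branch).

Steps most likely to fail:

1. Step 6 (proposed new method). The first tertiary radical may be reduced before it rearranges, which would simply hydrogenate the isopropenyl group, or the hindered C5=C6 alkene may resist the second hydrogen-atom transfer. The fallback uses known chemistry and sets out from 7: a cobalt–salen-catalysed MHAT with an N-fluoro-2,4,6-trimethylpyridinium oxidant and PhSiH3 (radical–polar-crossover semipinacol rearrangement, alkenyl migration through the tertiary cation) should give the ring-enlarged ketone 8, now isolated. Heterogeneous hydrogenation (H2, Pd/C, EtOAc), with addition from the α-face, then comes back to the route at 9.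

2. Step 10. The long-chain organometallic may form poorly (Wurtz coupling) or add badly to the hindered, polymerisable α-methylene ketone (conjugate addition, reduction). The fallback sets out from 12 and brings in the chain by sulfone alkylation instead. Lithiated methyl phenyl sulfone with CeCl3 is added to 12 and the alkoxides are trapped with methyl chloroformate to give the phenylsulfonylmethyl bis(methyl carbonate) F1. Palladium–formate reduction as in step 11 (ammonium formate, no amine base) gives the 9β-(phenylsulfonylmethyl) exo-methylene compound F2. Deprotonation with LiHMDS in THF/HMPA and SN2 alkylation with commercial (2E,6E)-farnesyl bromide gives the farnesylated sulfone F3. Reductive desulfonylation (SmI2, HMPA, THF/MeOH) comes back to the route at 17.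

3. Step 11. Hydride may be delivered to the unhindered CH2 terminus, giving the tetrasubstituted C8=C9 alkene, or to the β-face of C9. The fallback sets out from 16 and inverts the polarity: Pd(PPh3)4-catalysed reduction with SmI2 and i-PrOH in THF turns the π-allyl into an allylsamarium, which is protonated at the more substituted carbon C9 (SE2′) from the less hindered α-face, and comes back to the route at 17.

Further compounds
F0 | step 6 | none | none
F1 | step 10 | 9α-(phenylsulfonylmethyl)-4,4,10β-trimethyl-8-methylidene-5α-decalin-3β,9β-diyl bis(methyl carbonate) | COC(=O)O[C@H]1CC[C@]2(C)[C@](OC(=O)OC)(CS(=O)(=O)c3ccccc3)C(=C)CC[C@H]2C1(C)C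
F2 | step 10 | 9β-(phenylsulfonylmethyl)-4,4,10β-trimethyl-8-methylidene-5α-decalin-3β-yl methyl carbonate (9α-H) | COC(=O)O[C@H]1CC[C@]2(C)[C@@H](CS(=O)(=O)c3ccccc3)C(=C)CC[C@H]2C1(C)C
F3 | step 10 | 9β-[(3E,7E)-4,8,12-trimethyl-1-(phenylsulfonyl)trideca-3,7,11-trien-1-yl]-4,4,10β-trimethyl-8-methylidene-5α-decalin-3β-yl methyl carbonate (both C11 epimers) | COC(=O)O[C@H]1CC[C@]2(C)[C@@H](C(C/C=C(\C)CC/C=C(\C)CCC=C(C)C)S(=O)(=O)c3ccccc3)C(=C)CC[C@H]2C1(C)C
F0 | step 11 | none | none
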